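## The problem

Target **30** is the 1,15‑macrolactone of prostaglandin E3 carrying an acetate on O11. Prostanoid numbering is used throughout: lactone carbonyl C1, cyclopentane C8–C12, ketone C9, acetoxy carbon C11, carbinol C15, chain end C20. A 13‑membered lactone (C1–C8, C12–C15 and the ring oxygen) is fused across the C8–C12 bond of a cyclopentanone. It holds the Z‑C5=C6 and E‑C13=C14 double bonds, and a (Z)‑pent‑2‑enyl group hangs from C15.

C8, C11 and C12 are contiguous and all‑trans on the five‑membered ring. C11 can therefore direct C12 (addition anti to the C11 oxygen), and C12 can direct C8 (alkylation anti to the C12 chain). C15 is insulated from the ring by the E‑alkene and has to be set on its own by reagent control.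

The C9 ketone and the C11 acetate form a β‑acetoxy ketone, which loses acetic acid to the cross‑conjugated cyclopentenone under mild base; C8 is epimerisable. The C15 ester is allylic and can ionise, and neither Z‑alkene may be isomerised. The oxygens at C9, C11 and C15 end as ketone, acetate and lactone, so they must be told apart along the way.

The feature that makes the ring closure possible is the C4–C5 single bond. It joins a saturated ester arm (C1–C4) to the Z‑C5=C6 alkene, so cutting it leaves a terminal alkene that can be hydroborated and a Z‑alkenyl iodide whose geometry is fixed beforehand in a three‑carbon building block.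

## Retrosynthesis

**C9 oxidation level (30 ⇒ 29 ⇒ 28).** The β‑acetoxy ketone is unmasked last. Ketone **30** comes from the 9α‑alcohol **29** by a near‑neutral oxidation, and **29** from silyl ether **28**. Holding C9 as a silyl ether keeps a borane‑reducible ketone and a base‑labile β‑acetoxy ketone out of the ring‑closing step. No C–C bond is cut; the forward steps must only avoid base.

**C4–C5 (28 ⇒ 26 via 27).** The macrocycle is opened at the sp3–sp2 bond C4–C5. Lactonisation at C1–O15 would require the whole C1–C7 chain to be built first, and olefin metathesis at C5=C6 would leave the Z geometry to the ring. The C4–C5 cut instead takes the geometry from a preformed Z‑iodoalkene and closes the ring far from every stereocentre. Precursor **26** is an open cyclopentane with a but‑3‑enoate on O15 and a (Z)‑3‑iodoallyl group on C8. The forward reaction needs hydroboration of the terminal alkene only (borane **27**), then intramolecular B‑alkyl Suzuki–Miyaura coupling under high dilution.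

**O15–C1 and the oxygen relay (26 ⇒ 24 + 25; 24 ⇐ 23 ⇐ 22 ⇐ 21 ⇐ 20 ⇐ 19).** The ester is cut to alcohol **24** and but‑3‑enoic acid **25**. The three oxygens are sorted by three groups of graded lability:
- O11 arrives as a triethylsilyl ether (**19**) and is exchanged for the acetate (**22**, **23**).
- O9 is created by reduction (**20**) and held as the robust tert‑butyldimethylsilyl ether (**21**).
- O15 is a 4‑methoxybenzyl ether until just before acylation (**24**).

This costs six functional‑group steps. Each is a standard, orthogonal operation, and the isomerisation‑prone β,γ‑unsaturated ester is introduced only one step before it is used.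

**C12–C13 and C7–C8 (19 ⇒ 13 + 15 + 4).** Both ring–chain bonds are cut in one operation. A lithium alkenylzincate from iodide **13** adds to enone **15** anti to the C11 silyloxy group, and the zinc enolate is alkylated by allylic iodide **4** anti to the new C12 chain. Building the chains stepwise by olefinations from a bicyclic lactone would be longer. The three‑component coupling instead gives the all‑trans ring from the single stereocentre of **15** and brings in the E‑C13=C14, Z‑C17=C18 and Z‑C5=C6 geometries ready‑made. The forward reaction needs an enolate that alkylates faster than it equilibrates, hence the zincate and a reactive allylic iodide.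

**C14–C15 (13 ⇒ 11 ⇒ 10 ⇒ 9 ⇒ 6 + 7; 6 ⇐ 5).** The E‑iodoalkene **13** is traced to terminal alkyne **11** (hydrozirconation–iodination). Its C15 stereocentre comes from a catalytic asymmetric addition of the alkynylzinc of **7** to (Z)‑hex‑3‑enal **6**, made from (Z)‑hex‑3‑en‑1‑ol **5**, which already contains the Z‑C17=C18 alkene. Setting C15 on a C8 fragment avoids a late reduction of a C15 enone next to other reducible groups.

**Small building blocks (4 ⇐ 3 ⇐ 2 ⇐ 1; 15 ⇐ 14).** The Z‑iodoalkene comes from anti hydroiodination of methyl propiolate **1** (ester **2**), reduction (**3**) and iodination (**4**). Enone **15** is the silyl ether of (R)‑4‑hydroxycyclopent‑2‑enone **14**.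

## Roads not taken

**Alternative 1: organocatalytic Michael–Henry ring construction.**
- Cut: the ring bonds C8–C12 and C9–C10. Succinaldehyde A1 and (E)‑4,4‑dimethoxy‑1‑nitrobut‑1‑ene A2 would give the nitro hydroxy cyclopentanecarbaldehyde A3.
- Forward key step: a chiral secondary amine turns A1 into an enamine that adds through C12 to C8 of A2; the nitronate at C9 then closes onto the second aldehyde.
- Merits: the ring and the absolute configuration at C8 and C12 come from a catalyst and achiral materials. In this respect it is better than the chosen plan, which buys its ring stereochemistry with the enantiopure enone **14**.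
- Weak points: the hydroxyl of A3 sits on C10, but the target is oxygenated at C11, so an oxygen transposition is needed after the nitro group has served as the C9 carbonyl precursor. A3 carries only stubs of both chains, so the Z‑C5=C6 alkene, the E‑C13=C14 alkene and C15 would each need their own olefination or reduction. The 13‑membered ring is not addressed at all.
- Comparison: the chosen plan sets against the catalytic ring synthesis an enone with the C11 oxygen already in place, both chains arriving complete in one coupling, and a ring closure built into the design.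

**Alternative 2: samarium ketyl closure of C11–C12.**
- Cut: the ring bond C11–C12. The acyclic aldehyde vinyl sulfone A4 would give cyclopentanol A5.
- Forward key step: SmI2 reduces the C11 aldehyde to a ketyl that adds 5‑exo to C12 of the E‑vinyl sulfone.
- Merits: the conditions are mild, and the C11 hydroxyl of A5 emerges free and already distinguished from the silylated C9 oxygen. The chosen plan needs its silyl‑exchange steps for that, so here the alternative is better.
- Weak points: C8 and C9 must be set in the open chain before cyclisation, and the C11/C12 outcome rests on substrate control in a radical closure. The sulfone arm must still be converted into the E‑alkene with the C15 chain by Julia olefination. The but‑2‑ynyl arm on C8 must be extended and semi‑reduced in the presence of two other alkenes. The macrolactone remains to be closed.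
- Comparison: the chosen plan sets against the free C11 hydroxyl a three‑component coupling that controls all ring stereocentres from one and supplies all three alkene geometries preformed.

**Alternative 3: alkyne metathesis at C13–C14 and trans semi‑reduction.**
- Cut: the C13–C14 bond. The diyne ester A6 would give cycloalkyne A7.
- Forward key step: the propynyl groups on C12 and C15 undergo ring‑closing alkyne metathesis with (4‑MeOC6H4C≡)Mo(OSiPh3)3. The E‑alkene would follow by trans‑hydrosilylation with [Cp*Ru(MeCN)3]PF6 and protodesilylation.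
- Merits: the catalyst ignores the alkenes and tolerates the ketone and acetate. A7 can therefore carry the C9 carbonyl, and the reduction, silylation, desilylation and oxidation of the chosen route (steps 11, 12, 18, 19) would not be needed. That is a real saving of four steps.
- Weak points: A6 needs an alkynyl group on C12, which cuprates do not transfer to enones, and a propargylic ester stereocentre at C15. The alkyne to be formed is flanked by two branched carbons. The E‑alkene costs two steps after ring closure, and the fluoride of the second step endangers the β‑acetoxy ketone.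
- Comparison: the chosen plan sets against the four saved steps an E‑C13=C14 alkene carried in from fragment **13**, an ordinary alkenyl conjugate addition, and a ring closure after which no further change to the carbon skeleton is needed.

Key step: step 17

Assumption: in step 5 the BINOL antipode is written for delivery of the alkynyl group to the Re face of aldehyde 6, the sense required for 15S; should this aldehyde respond in the opposite sense, the other antipode is used.

## Route

Step 1
Reactants: 1 methyl propiolate
Product: 2 methyl (Z)-3-iodoprop-2-enoate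
Conditions: NaI, AcOH, 70 °C
Reagents that add atoms: sodium iodide, [Na+].[I-]
Why: Conjugate addition of iodide to the ynoate and anti protonation of the allenolate (hydroiodination) should give the Z-iodoacrylate as the kinetic product.

Step 2
Reactants: 2 methyl (Z)-3-iodoprop-2-enoate
Product: 3 (Z)-3-iodoprop-2-en-1-ol
Conditions: i-Bu2AlH, CH2Cl2, −78 → 0 °C; aq. potassium sodium tartrate
Reagents that add atoms: none
Why: Aluminium hydride reduction of the ester at low temperature should leave the C–I bond and the Z geometry untouched.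

Step 3
Reactants: 3 (Z)-3-iodoprop-2-en-1-ol
Product: 4 (Z)-1,3-diiodoprop-1-ene
Conditions: PPh3, I2, imidazole, CH2Cl2, 0 °C, dark; used at once
Reagents that add atoms: iodine, II
Why: Appel-type iodination converts the primary allylic alcohol through its oxyphosphonium salt into the allylic iodide by SN2 displacement, without touching the alkenyl iodide.

Step 4
Reactants: 5 (Z)-hex-3-en-1-ol
Product: 6 (Z)-hex-3-enal
Conditions: Dess–Martin periodinane, NaHCO3, CH2Cl2, 0 °C; used crude
Reagents that add atoms: none
Why: Dess–Martin oxidation under bicarbonate buffer is mild enough to give the skipped enal without moving the double bond into conjugation; the aldehyde is used directly.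

Step 5
Reactants: 6 (Z)-hex-3-enal; 7 ethynyltrimethylsilane
Product: 9 (3S,5Z)-1-(trimethylsilyl)oct-5-en-1-yn-3-ol, via alkynylzinc 8 (not isolated)
Conditions: 7, Et2Zn, Cy2NH (cat.), Et2O, rt; (R)-BINOL (20 mol %), Ti(OiPr)4 (50 mol %); then 6, 0 °C → rt
Reagents that add atoms: none
Why: Catalytic asymmetric alkynylzinc addition to an aldehyde under BINOL–titanium control; delivery to the Re face sets C15 as S, and the Lewis-acidic, weakly basic medium should spare the enolisable skipped enal.

Step 6
Reactants: 9 (3S,5Z)-1-(trimethylsilyl)oct-5-en-1-yn-3-ol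
Product: 10 (3S,5Z)-oct-5-en-1-yn-3-ol
Conditions: K2CO3 (cat.), MeOH, rt
Reagents that add atoms: none
Why: Methanolysis of the C(sp)–Si bond frees the terminal alkyne without affecting the carbinol centre.

Step 7
Reactants: 10 (3S,5Z)-oct-5-en-1-yn-3-ol
Product: 11 (3S,5Z)-3-(4-methoxybenzyloxy)oct-5-en-1-yne
Conditions: NaH, 4-methoxybenzyl chloride, Bu4NI (cat.), THF/DMF, 0 °C → rt
Reagents that add atoms: 4-methoxybenzyl chloride, COc1ccc(CCl)cc1
Why: Williamson etherification of the alkoxide; the ether survives organolithium, silylation and acylation steps and is later removed oxidatively, orthogonal to silyl ethers and esters.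

Step 8
Reactants: 11 (3S,5Z)-3-(4-methoxybenzyloxy)oct-5-en-1-yne
Product: 13 (1E,3S,5Z)-1-iodo-3-(4-methoxybenzyloxy)octa-1,5-diene, via alkenylzirconocene chloride 12 (not isolated)
Conditions: Cp2Zr(H)Cl, THF, rt; then I2, 0 °C
Reagents that add atoms: iodine, II
Why: Hydrozirconation adds Zr–H syn across the terminal alkyne with zirconium on the terminal carbon, and iodinolysis with retention gives the E-iodoalkene; the internal Z-alkene reacts much more slowly.

Step 9
Reactants: 14 (R)-4-hydroxycyclopent-2-en-1-one
Product: 15 (R)-4-(triethylsilyloxy)cyclopent-2-en-1-one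
Conditions: Et3SiCl, imidazole, CH2Cl2, 0 °C
Reagents that add atoms: chlorotriethylsilane, CC[Si](Cl)(CC)CC
Why: Standard silylation; the triethylsilyl ether is chosen because it can later be removed in the presence of a tert-butyldimethylsilyl ether.

Step 10
Reactants: 13 (1E,3S,5Z)-1-iodo-3-(4-methoxybenzyloxy)octa-1,5-diene; 15 (R)-4-(triethylsilyloxy)cyclopent-2-en-1-one; 4 (Z)-1,3-diiodoprop-1-ene
Product: 19 (2R,3R,4R)-2-[(Z)-3-iodoprop-2-enyl]-3-[(1E,3S,5Z)-3-(4-methoxybenzyloxy)octa-1,5-dienyl]-4-(triethylsilyloxy)cyclopentan-1-one, via alkenyllithium 16 (not isolated), via lithium alkenyldimethylzincate 17 (not isolated), via zinc enolate 18 (not isolated)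
Conditions: 13, t-BuLi (2 equiv), Et2O, −78 °C; Me2Zn, −78 → 0 °C; 15, THF, −78 °C; then HMPA, 4 (excess), −78 → −40 °C
Reagents that add atoms: none
Why: Three-component coupling (iodine–lithium exchange, zincate conjugate addition, enolate alkylation): the alkenyl group adds anti to the C11 silyloxy group and sets C12, and the zinc enolate is alkylated anti to the new C12 chain and sets C8, giving the all-trans ring. The zinc enolate with HMPA alkylates reactive allylic iodides faster than it equilibrates.

Step 11
Reactants: 19 the cyclopentanone from step 10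
Product: 20 (1S,2R,3R,4R)-2-[(Z)-3-iodoprop-2-enyl]-3-[(1E,3S,5Z)-3-(4-methoxybenzyloxy)octa-1,5-dienyl]-4-(triethylsilyloxy)cyclopentan-1-ol
Conditions: Li[HB(s-Bu)3], THF, −78 °C
Reagents that add atoms: none
Why: The bulky borohydride attacks the C9 carbonyl from the face opposite the adjacent C8 side chain, which should give the 9α-alcohol; the alkenyl iodide is inert at this temperature.

Step 12
Reactants: 20 the 9α-alcohol
Product: 21 9α-O-tert-butyldimethylsilyl ether of 20 (8R,9S,11R,12R,15S; O11 triethylsilyl; O15 4-methoxybenzyl)
Conditions: TBSOTf, 2,6-lutidine, CH2Cl2, −78 → 0 °C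
Reagents that add atoms: tert-butyldimethylsilyl trifluoromethanesulfonate, CC(C)(C)[Si](C)(C)OS(=O)(=O)C(F)(F)F
Why: The silyl triflate silylates the hindered secondary C9 hydroxyl under non-nucleophilic base, leaving the triethylsilyl and 4-methoxybenzyl ethers in place.

Step 13
Reactants: 21 the bis-silyl ether
Product: 22 11α-alcohol (8R,9S,11R,12R,15S; O9 tert-butyldimethylsilyl; O15 4-methoxybenzyl)
Conditions: PPTS (cat.), MeOH/CH2Cl2, 0 °C
Reagents that add atoms: none
Why: Acid-catalysed methanolysis cleaves the triethylsilyl ether far faster than the bulkier, more hindered tert-butyldimethylsilyl ether at C9.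

Step 14
Reactants: 22 the 11α-alcohol
Product: 23 11α-acetate (8R,9S,11R,12R,15S; O9 tert-butyldimethylsilyl; O15 4-methoxybenzyl)
Conditions: Ac2O, pyridine, DMAP (cat.), CH2Cl2, rt
Reagents that add atoms: acetic anhydride, CC(=O)OC(C)=O
Why: DMAP-catalysed acetylation of the only free hydroxyl; no ketone is present, so no β-elimination can occur.

Step 15
Reactants: 23 the 11α-acetate
Product: 24 15-alcohol (8R,9S,11R,12R,15S; O9 tert-butyldimethylsilyl; O11 acetyl)
Conditions: DDQ, CH2Cl2/pH 7 phosphate buffer, 0 °C
Reagents that add atoms: none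
Why: Oxidative cleavage of the 4-methoxybenzyl ether (hydride abstraction to the oxocarbenium ion and hydrolysis) leaves silyl ether, acetate, alkenes and alkenyl iodide untouched under buffered conditions.

Step 16
Reactants: 24 the 15-alcohol; 25 but-3-enoic acid
Product: 26 15-O-but-3-enoate (8R,9S,11R,12R,15S; O9 tert-butyldimethylsilyl; O11 acetyl; C8 (Z)-3-iodoprop-2-enyl)
Conditions: DCC, DMAP (cat.), CH2Cl2, −20 → 0 °C
Reagents that add atoms: none
Why: Steglich esterification acylates O15 with retention at C15; low temperature and a small amount of DMAP are used to limit migration of the β,γ-double bond into conjugation.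

Step 17
Reactants: 26 the 15-O-but-3-enoate
Product: 28 9α-O-tert-butyldimethylsilyl prostaglandin F3α 1,15-lactone 11-acetate (8R,9S,11R,12R,15S; 5Z,13E,17Z), via B-alkyl-9-borabicyclononane 27 (not isolated)
Conditions: 9-BBN-H dimer, THF, 0 °C → rt; then slow addition to Pd(dppf)Cl2 (10 mol %), AsPh3 (20 mol %), Cs2CO3, DMF/THF/H2O, rt, ca. 1 mM
Reagents that add atoms: none
Why: 9-BBN-H should add only to the monosubstituted C3=C4 alkene of the but-3-enoate, with boron on C4, because the disubstituted alkenes, the iodoalkene and the ester carbonyls react far more slowly with this hindered borane; this gives 27. Zerovalent palladium formed from Pd(dppf)Cl2 inserts into the C5–I bond with retention, the base turns the borane into a borate that transfers the primary C4 alkyl group to palladium, and reductive elimination joins C4 to C5 with the Z geometry of C5=C6 intact. The closest known reaction type is the B-alkyl Suzuki–Miyaura macrocyclisation of a hydroborated terminal alkene onto a Z-alkenyl iodide. The 13-membered lactone closes by intramolecular transmetalation through a 14-membered palladacycle that contracts on reductive elimination, and slow addition at high dilution favours this over intermolecular coupling. No stereocentre is formed, and the five existing ones are remote from the reacting carbons. The step needs oxidative addition at the alkenyl iodide to outrun ionisation of the allylic C15 ester, which the much faster insertion into the C(sp2)–I bond at room temperature should secure. It also needs the C11 acetate to survive, which the mild carbonate base and the masking of C9 as a silyl ether should allow.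

Step 18
Reactants: 28 the silylated macrolactone
Product: 29 prostaglandin F3α 1,15-lactone 11-acetate (8R,9S,11R,12R,15S; 5Z,13E,17Z)
Conditions: HF·pyridine, pyridine, THF, 0 °C → rt
Reagents that add atoms: none
Why: Fluoride cleaves the Si–O bond under buffered, weakly acidic conditions that spare the acetate and the allylic lactone; the alcohol is oxidised without delay to forestall acetyl migration from O11 to O9.

Step 19
Reactants: 29 the 9α-alcohol
Product: 30 prostaglandin E3 1,15-lactone 11-acetate (8R,11R,12R,15S; 5Z,13E,17Z)
Conditions: Dess–Martin periodinane, NaHCO3, CH2Cl2, 0 °C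
Reagents that add atoms: none
Why: Dess–Martin oxidation forms the C9 ketone under near-neutral conditions, so the β-acetoxy ketone should not eliminate acetic acid and C8 should not epimerise.

## Compound list

1 | methyl propiolate | C#CC(=O)OC | starting material
2 | methyl (Z)-3-iodoprop-2-enoate | COC(=O)/C=C\I | intermediate
3 | (Z)-3-iodoprop-2-en-1-ol | OC/C=C\I | intermediate
4 | (Z)-1,3-diiodoprop-1-ene | IC/C=C\I | intermediate
5 | (Z)-hex-3-en-1-ol | CC/C=C\CCO | starting material
6 | (Z)-hex-3-enal | CC/C=C\CC=O | intermediate
7 | ethynyltrimethylsilane | C#C[Si](C)(C)C | starting material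
8 | ethyl[(trimethylsilyl)ethynyl]zinc | CC[Zn]C#C[Si](C)(C)C | intermediate
9 | (3S,5Z)-1-(trimethylsilyl)oct-5-en-1-yn-3-ol | CC/C=C\C[C@H](O)C#C[Si](C)(C)C | intermediate
10 | (3S,5Z)-oct-5-en-1-yn-3-ol | CC/C=C\C[C@H](O)C#C | intermediate
11 | (3S,5Z)-3-(4-methoxybenzyloxy)oct-5-en-1-yne | CC/C=C\C[C@H](OCc1ccc(OC)cc1)C#C | intermediate
12 | chlorobis(cyclopentadienyl)[(1E,3S,5Z)-3-(4-methoxybenzyloxy)octa-1,5-dien-1-yl]zirconium | CC/C=C\C[C@H](OCc1ccc(OC)cc1)/C=C/[Zr](Cl)(C1C=CC=C1)C1C=CC=C1 | intermediate
13 | (1E,3S,5Z)-1-iodo-3-(4-methoxybenzyloxy)octa-1,5-diene | CC/C=C\C[C@H](OCc1ccc(OC)cc1)/C=C/I | intermediate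
14 | (R)-4-hydroxycyclopent-2-en-1-one | O=C1C=C[C@H](O)C1 | starting material
15 | (R)-4-(triethylsilyloxy)cyclopent-2-en-1-one | O=C1C=C[C@H](O[Si](CC)(CC)CC)C1 | intermediate
16 | [(1E,3S,5Z)-3-(4-methoxybenzyloxy)octa-1,5-dien-1-yl]lithium | CC/C=C\C[C@H](OCc1ccc(OC)cc1)/C=C/[Li] | intermediate
17 | lithium dimethyl[(1E,3S,5Z)-3-(4-methoxybenzyloxy)octa-1,5-dien-1-yl]zincate | CC/C=C\C[C@H](OCc1ccc(OC)cc1)/C=C/[Zn-](C)C.[Li+] | intermediate
18 | lithium dimethylzincate enolate of (3R,4R)-3-[(1E,3S,5Z)-3-(4-methoxybenzyloxy)octa-1,5-dienyl]-4-(triethylsilyloxy)cyclopentanone (C8=C9 enolate) | CC/C=C\C[C@H](OCc1ccc(OC)cc1)/C=C/[C@H]1[C@H](O[Si](CC)(CC)CC)CC(O[Zn-](C)C)=C1.[Li+] | intermediate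
19 | (2R,3R,4R)-2-[(Z)-3-iodoprop-2-enyl]-3-[(1E,3S,5Z)-3-(4-methoxybenzyloxy)octa-1,5-dienyl]-4-(triethylsilyloxy)cyclopentan-1-one | CC/C=C\C[C@H](OCc1ccc(OC)cc1)/C=C/[C@H]1[C@H](O[Si](CC)(CC)CC)CC(=O)[C@@H]1C/C=C\I | intermediate
20 | (1S,2R,3R,4R)-2-[(Z)-3-iodoprop-2-enyl]-3-[(1E,3S,5Z)-3-(4-methoxybenzyloxy)octa-1,5-dienyl]-4-(triethylsilyloxy)cyclopentan-1-ol | CC/C=C\C[C@H](OCc1ccc(OC)cc1)/C=C/[C@H]1[C@H](O[Si](CC)(CC)CC)C[C@H](O)[C@@H]1C/C=C\I | intermediate
21 | tert-butyldimethylsilyl ether of 20 at O9 (8R,9S,11R,12R,15S; O11 triethylsilyl, O15 4-methoxybenzyl) | CC/C=C\C[C@H](OCc1ccc(OC)cc1)/C=C/[C@H]1[C@H](O[Si](CC)(CC)CC)C[C@H](O[Si](C)(C)C(C)(C)C)[C@@H]1C/C=C\I | intermediate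
22 | (1R,2R,3R,4S)-4-(tert-butyldimethylsilyloxy)-3-[(Z)-3-iodoprop-2-enyl]-2-[(1E,3S,5Z)-3-(4-methoxybenzyloxy)octa-1,5-dienyl]cyclopentan-1-ol | CC/C=C\C[C@H](OCc1ccc(OC)cc1)/C=C/[C@H]1[C@H](O)C[C@H](O[Si](C)(C)C(C)(C)C)[C@@H]1C/C=C\I | intermediate
23 | acetate of 22 at O11 (8R,9S,11R,12R,15S) | CC/C=C\C[C@H](OCc1ccc(OC)cc1)/C=C/[C@H]1[C@H](OC(C)=O)C[C@H](O[Si](C)(C)C(C)(C)C)[C@@H]1C/C=C\I | intermediate
24 | (1R,2R,3R,4S)-4-(tert-butyldimethylsilyloxy)-2-[(1E,3S,5Z)-3-hydroxyocta-1,5-dienyl]-3-[(Z)-3-iodoprop-2-enyl]cyclopentyl acetate | CC/C=C\C[C@H](O)/C=C/[C@H]1[C@H](OC(C)=O)C[C@H](O[Si](C)(C)C(C)(C)C)[C@@H]1C/C=C\I | intermediate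
25 | but-3-enoic acid | C=CCC(=O)O | starting material
26 | but-3-enoate of 24 at O15 (8R,9S,11R,12R,15S; Z-iodoalkene, O9 tert-butyldimethylsilyl, O11 acetyl) | CC/C=C\C[C@H](OC(=O)CC=C)/C=C/[C@H]1[C@H](OC(C)=O)C[C@H](O[Si](C)(C)C(C)(C)C)[C@@H]1C/C=C\I | intermediate
27 | 4-(9-borabicyclo[3.3.1]nonan-9-yl)butanoate of 24 at O15 (8R,9S,11R,12R,15S) | CC/C=C\C[C@H](OC(=O)CCCB1C2CCCC1CCC2)/C=C/[C@H]1[C@H](OC(C)=O)C[C@H](O[Si](C)(C)C(C)(C)C)[C@@H]1C/C=C\I | intermediate
28 | 9α-O-tert-butyldimethylsilyl prostaglandin F3α 1,15-lactone 11-acetate (8R,9S,11R,12R,15S; 5Z,13E,17Z) | CC/C=C\C[C@H]1/C=C/[C@H]2[C@H](OC(C)=O)C[C@H](O[Si](C)(C)C(C)(C)C)[C@@H]2C/C=C\CCCC(=O)O1 | intermediate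
29 | prostaglandin F3α 1,15-lactone 11-acetate (8R,9S,11R,12R,15S; 5Z,13E,17Z) | CC/C=C\C[C@H]1/C=C/[C@H]2[C@H](OC(C)=O)C[C@H](O)[C@@H]2C/C=C\CCCC(=O)O1 | intermediate
30 | prostaglandin E3 1,15-lactone 11-acetate (8R,11R,12R,15S; 5Z,13E,17Z) | CC/C=C\C[C@H]1/C=C/[C@H]2[C@H](OC(C)=O)CC(=O)[C@@H]2C/C=C\CCCC(=O)O1 | target

## Step count and least certain steps

Total step count: 19. Longest linear sequence: 15 steps (5 → 6 → 9 → 10 → 11 → 13 → 19 → 20 → 21 → 22 → 23 → 24 → 26 → 28 → 29 → 30).

**Step 17 (key step).** Most likely to go wrong:
- intermolecular coupling leading to oligomers, because a 13‑membered ring with three alkenes is only moderately preorganised;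
- ionisation of the allylic C15 carboxylate by zerovalent palladium, which would scramble C15 or open the chain;
- protodeboronation of the alkylborane, or slow hydrolysis of the acetate by the aqueous base.

Fallback, setting out from alcohol 24 and returning at 28: the same C4–C5 bond would be made intermolecularly and the ring closed by lactonisation instead. But‑3‑enoic acid 25 would be esterified with 2‑(trimethylsilyl)ethanol to give 2‑(trimethylsilyl)ethyl but‑3‑enoate F1. Hydroboration with 9‑BBN‑H would give the borane F2, which would be coupled with 24 under the Pd(dppf)Cl2/AsPh3/Cs2CO3 conditions to give the seco ester F3, in which no allylic ester is present. Tris(dimethylamino)sulfonium difluorotrimethylsilicate in DMF at 0 °C would free the seco acid F4. Yamaguchi macrolactonisation (2,4,6‑trichlorobenzoyl chloride, Et3N, then DMAP in toluene at high dilution) would then close O15–C1 to give 28.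

**Step 10.** Most likely to go wrong:
- proton transfer between the product ketone and the zinc enolate before alkylation, giving loss of regiocontrol, the simple conjugate adduct, or β‑elimination of the C11 silyloxy group;
- base‑induced decomposition of the doubly iodinated electrophile 4.

Fallback, setting out from 13 and 15 and returning at 19: the zinc enolate would be trapped with the more reactive 3‑bromo‑1‑(trimethylsilyl)prop‑1‑yne to give the silylpropargyl ketone F5. Iododesilylation with N‑iodosuccinimide and catalytic AgNO3 would give the iodoalkyne F6. Syn reduction with diimide (2‑nitrobenzenesulfonyl hydrazide, Et3N) would then deliver the Z‑iodoalkene 19, so that the Z geometry is made after the C7–C8 bond and not carried through the alkylation.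

**Step 5.** Most likely to go wrong: migration of the C17=C18 double bond of the skipped enal into conjugation, self‑aldol condensation, or insufficient facial selectivity with this unbranched aldehyde.

Fallback, setting out from 6 and returning at 13 (bypassing steps 5–8): addition of (E)‑2‑(tributylstannyl)vinyllithium (from (E)‑1,2‑bis(tributylstannyl)ethene and n‑BuLi) at −78 °C would give the racemic stannyl alcohol F7. Iodine would convert it into the racemic iodo alcohol F8. A Sharpless kinetic resolution with Ti(OiPr)4, D‑(−)‑diisopropyl tartrate and t‑BuOOH would recover the (S)‑iodo alcohol F9 while the R enantiomer is consumed as the epoxy alcohol F10. Protection of F9 with 4‑methoxybenzyl 2,2,2‑trichloroacetimidate and catalytic acid would give 13. At most half of the material is usable, which is the price of the robust resolution.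

**Step 16.** Most likely to go wrong: base‑catalysed migration of the C3=C4 double bond into conjugation during acylation, through the acylpyridinium salt or a vinylketene. The resulting but‑2‑enoate cannot be hydroborated at C4.

Fallback, setting out from 24 and returning at 26: 24 would be esterified (DCC, DMAP) with 4‑(phenylselanyl)butanoic acid F11, made from γ‑butyrolactone and sodium benzeneselenolate, which has no double bond to migrate. This gives the selenide ester F12. Oxidation with H2O2 in the presence of pyridine and syn elimination of the selenoxide would unveil the terminal alkene of 26 under non‑basic conditions.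

## Further compounds

F1 | step 17 | 2-(trimethylsilyl)ethyl but-3-enoate | C=CCC(=O)OCC[Si](C)(C)C
F2 | step 17 | 2-(trimethylsilyl)ethyl 4-(9-borabicyclo[3.3.1]nonan-9-yl)butanoate | C[Si](C)(C)CCOC(=O)CCCB1C2CCCC1CCC2
F3 | step 17 | seco ester: 2-(trimethylsilyl)ethyl (5Z,8R,9S,11R,12R,13E,15S,17Z)-11-acetoxy-9-(tert-butyldimethylsilyloxy)-15-hydroxyprosta-5,13,17-trienoate | CC/C=C\C[C@H](O)/C=C/[C@H]1[C@H](OC(C)=O)C[C@H](O[Si](C)(C)C(C)(C)C)[C@@H]1C/C=C\CCCC(=O)OCC[Si](C)(C)C
F4 | step 17 | seco acid: (5Z,8R,9S,11R,12R,13E,15S,17Z)-11-acetoxy-9-(tert-butyldimethylsilyloxy)-15-hydroxyprosta-5,13,17-trienoic acid | CC/C=C\C[C@H](O)/C=C/[C@H]1[C@H](OC(C)=O)C[C@H](O[Si](C)(C)C(C)(C)C)[C@@H]1C/C=C\CCCC(=O)O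
F5 | step 10 | (2R,3R,4R)-3-[(1E,3S,5Z)-3-(4-methoxybenzyloxy)octa-1,5-dienyl]-4-(triethylsilyloxy)-2-[3-(trimethylsilyl)prop-2-ynyl]cyclopentan-1-one | CC/C=C\C[C@H](OCc1ccc(OC)cc1)/C=C/[C@H]1[C@H](O[Si](CC)(CC)CC)CC(=O)[C@@H]1CC#C[Si](C)(C)C
F6 | step 10 | (2R,3R,4R)-2-(3-iodoprop-2-ynyl)-3-[(1E,3S,5Z)-3-(4-methoxybenzyloxy)octa-1,5-dienyl]-4-(triethylsilyloxy)cyclopentan-1-one | CC/C=C\C[C@H](OCc1ccc(OC)cc1)/C=C/[C@H]1[C@H](O[Si](CC)(CC)CC)CC(=O)[C@@H]1CC#CI
F7 | step 5 | racemic (1E,5Z)-1-(tributylstannyl)octa-1,5-dien-3-ol | CC/C=C\CC(O)/C=C/[Sn](CCCC)(CCCC)CCCC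
F8 | step 5 | racemic (1E,5Z)-1-iodoocta-1,5-dien-3-ol | CC/C=C\CC(O)/C=C/I
F9 | step 5 | (1E,3S,5Z)-1-iodoocta-1,5-dien-3-ol | CC/C=C\C[C@H](O)/C=C/I
F10 | step 5 | (1R,3Z)-1-[(2R,3R)-3-iodooxiran-2-yl]hex-3-en-1-ol | I[C@H]1O[C@@H]1[C@H](O)C/C=C\CC
F11 | step 16 | 4-(phenylselanyl)butanoic acid | O=C(O)CCC[Se]c1ccccc1
F12 | step 16 | 4-(phenylselanyl)butanoate of 24 at O15 (8R,9S,11R,12R,15S) | CC/C=C\C[C@H](OC(=O)CCC[Se]c1ccccc1)/C=C/[C@H]1[C@H](OC(C)=O)C[C@H](O[Si](C)(C)C(C)(C)C)[C@@H]1C/C=C\I
A1 | alternative 1 | succinaldehyde | O=CCCC=O
A2 | alternative 1 | (E)-4,4-dimethoxy-1-nitrobut-1-ene | COC(OC)C/C=C/[N+](=O)[O-]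
A3 | alternative 1 | nitro hydroxy cyclopentanecarbaldehyde (C12 formyl, C8 2,2-dimethoxyethyl, C9 nitro, C10 hydroxyl) | O=C[C@H]1C[C@H](O)[C@@H]([N+](=O)[O-])[C@@H]1CC(OC)OC
A4 | alternative 2 | acyclic aldehyde E-vinyl sulfone (C11 aldehyde, C9 silyl ether, C8 but-2-ynyl) | O=CC[C@@H](O[Si](C)(C)C(C)(C)C)[C@H](CC#CC)/C=C/S(=O)(=O)c1ccccc1
A5 | alternative 2 | cyclopentanol with C12 phenylsulfonylmethyl arm, C9 silyl ether and C8 but-2-ynyl group | O=S(=O)(c1ccccc1)C[C@H]1[C@H](O)C[C@@H](O[Si](C)(C)C(C)(C)C)[C@@H]1CC#CC
A6 | alternative 3 | diyne ester (prop-1-ynyl groups on C12 and C15, C1–O15 ester in place) | CC/C=C\C[C@H](OC(=O)CCC/C=C\C[C@H]1C(=O)C[C@@H](OC(C)=O)[C@@H]1C#CC)C#CC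
A7 | alternative 3 | 13,14-didehydro macrolactone (cycloalkyne) | CC/C=C\C[C@H]1C#C[C@H]2[C@H](OC(C)=O)CC(=O)[C@@H]2C/C=C\CCCC(=O)O1
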